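The route rests on disconnecting the C4–C5 bond of the single cyclohexane ring (C1 CHOAc, C2 CH2, C3 CHBr, C4 CMe2, C5 CHCl, C6 alkene carbon; side chain C7H=, C8H2Br). The equatorial C3 bromide next to quaternary C4 and the allylic array Cl–C5–C6=C7–C8–Br are the imprint of Br+ on an acyclic 1,5-diene whose terminator is a chlorinated 1,3-diene. One operation closes the ring, makes C4–C5, C3–Br and C8–Br, shifts unsaturation to C6=C7 and sets C3 and C5. Its precursor carries, on the (S)-configured silyloxy carbon C1, a prenyl group and a buta-1,3-dien-2-yl group whose terminal chlorine is cis to C1 (Z).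

Key step: step 6

Remark: locants C1–C8 are those defined above, and systematic names keep their own. The descriptors re-derived from the target SMILES are 1S, 3R, 5R and Z at C6=C7, so O and Br are cis and equatorial, Cl is trans to both and axial, and C8 is cis to C5.

Step 1
Reactants: 1 methyl (S)-glycidate; 2 2-methylprop-1-enylmagnesium bromide (commercial THF solution)
Product: 3 methyl (S)-2-hydroxy-5-methylhex-4-enoate
Conditions: CuI (10 mol %), THF, −78 to −40 °C; aq. NH4Cl
Reagents that add atoms: none
Why: Copper-catalysed SN2 opening of a terminal epoxide by a Grignard reagent goes to the unsubstituted carbon (future C2) and, at low temperature, outruns addition to the ester; no bond at the stereocentre is touched, so C1 keeps the S configuration of 1.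

Step 2
Reactants: 3 methyl (S)-2-hydroxy-5-methylhex-4-enoate
Product: 4 methyl (S)-5-methyl-2-(triethylsilyloxy)hex-4-enoate
Conditions: Et3SiCl, imidazole, CH2Cl2, 0 °C to rt
Reagents that add atoms: chlorotriethylsilane CC[Si](Cl)(CC)CC
Why: Routine silyl ether formation; triethylsilyl covers the hydroxyl during the hydride and carbonate stages of step 3 yet is labile enough to fall off in the acidic work-up there, which saves a separate deprotection.

Step 3
Reactants: 4 methyl (S)-5-methyl-2-(triethylsilyloxy)hex-4-enoate; 5 dimethyl (1-diazo-2-oxopropyl)phosphonate (Ohira–Bestmann reagent)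
Product: 8 (S)-6-methylhept-5-en-1-yn-3-ol, via silyloxy aldehyde 6 (not isolated), via triethylsilyl alkyne 7 (not isolated)
Conditions: i-Bu2AlH, CH2Cl2, −78 °C; MeOH, then K2CO3, 5, 0 °C to rt; 1 M HCl, rt
Reagents that add atoms: none
Why: Partial reduction of an α-silyloxy ester stops at the chelated aluminium hemiacetal, the aldehyde released by methanol undergoes Seyferth–Gilbert homologation with the Ohira–Bestmann reagent under carbonate conditions mild enough to leave the α-stereocentre alone (a known one-flask ester-to-alkyne sequence), and dilute acid then strips the triethylsilyl group; the new carbon is C5.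

Step 4
Reactants: 8 (S)-6-methylhept-5-en-1-yn-3-ol; 9 vinylmagnesium bromide
Product: 11 (S,Z)-3-(chloromethylidene)-7-methylocta-1,6-dien-4-ol, via oxamagnesacycle 10 (not isolated)
Conditions: 9 (3.5 equiv), CuI (20 mol %), THF, −20 °C to rt; NCS, −78 to 0 °C; aq. NH4Cl/Na2S2O3
Reagents that add atoms: N-chlorosuccinimide O=C1CCC(=O)N1Cl
Why: Alkoxide-directed, copper-catalysed anti-carbomagnesiation of a propargylic alcohol places vinyl on the proximal alkyne carbon C6 and magnesium on C5, held cis to C1 in a five-membered chelate, and electrophilic chlorination of the alkenylmagnesium with retention therefore gives only the Z chloroalkene (Cl cis to C1), which olefination of a ketone could not guarantee.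

Step 5
Reactants: 11 (S,Z)-3-(chloromethylidene)-7-methylocta-1,6-dien-4-ol
Product: 12 (S,Z)-3-(chloromethylidene)-7-methylocta-1,6-dien-4-yl tert-butyldimethylsilyl ether
Conditions: t-BuMe2SiOTf, 2,6-lutidine, CH2Cl2, −78 to 0 °C
Reagents that add atoms: tert-butyldimethylsilyl triflate CC(C)(C)[Si](C)(C)OS(=O)(=O)C(F)(F)F
Why: Silylation with the silyl triflate and a hindered base is reliable for a crowded secondary allylic alcohol; tert-butyldimethylsilyl is chosen because it carries no carbonyl oxygen, shields the ether oxygen from taking part in step 6 and later leaves under acidic fluoride that spares an allylic bromide.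

Step 6
Reactants: 12 (S,Z)-3-(chloromethylidene)-7-methylocta-1,6-dien-4-yl tert-butyldimethylsilyl ether
Product: 13 tert-butyl{[(1S,2Z,3R,5R)-5-bromo-2-(2-bromoethylidene)-3-chloro-4,4-dimethylcyclohexyl]oxy}dimethylsilane
Conditions: Et2SBr·SbCl5Br (1.1 equiv), MeNO2, −25 °C, 5 min; aq. Na2SO3/NaHCO3; crude product, LiBr, acetone, rt
Reagents that add atoms: bromodiethylsulfonium bromopentachloroantimonate CC[S+](Br)CC.Cl[Sb-](Cl)(Cl)(Cl)(Cl)Br; lithium bromide [Li+].[Br-] (exchange at C8 only)
Why: Proposed new method: the sulfonium ion hands Br+ to the C3=C4 prenyl alkene, the developing C4 cation is attacked by the chlorovinyl carbon C5 of the diene, and the resulting C6–C7–C8 allyl cation takes bromide from the antimonate at its unhindered primary end C8; the closest known reaction type is the bromonium-initiated cation–olefin (polyene) cyclisation with this reagent, to which a 1-chlorodiene terminator and halide capture are new. The cyclohexane closes 6-endo-trig at C5=C6 through a chair. C3 is controlled by C1, because A(1,3) strain between the Z chlorine and the C1 substituents turns C1–H into the diene plane and the silyloxy group equatorial, and anti opening of the bromonium ion within that chair leaves bromine equatorial and cis to oxygen (3R). C5 is controlled by the alkene geometry, since the C5 substituent cis to the ring atom C1, here chlorine, becomes axial as C5 pyramidalises (5R). The C6=C7 geometry follows from reaction through the s-cis diene rotamer, which keeps C8 away from the equatorial silyloxy group and beside the small equatorial C5–H, and the LiBr stage (Finkelstein exchange, degenerate for 13) turns any C8 chloride drawn from the antimonate into the bromide while the hindered C3 and C5 halides stay inert. The chemoselectivity needed, Br+ on the prenyl alkene and not on the diene, is secured by the trisubstituted alkene being far more electron-rich than a diene bearing chlorine and an allylic oxygen, as in the site-selective electrophilic additions of myrcene.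

Step 7
Reactants: 13 tert-butyl{[(1S,2Z,3R,5R)-5-bromo-2-(2-bromoethylidene)-3-chloro-4,4-dimethylcyclohexyl]oxy}dimethylsilane
Product: 14 (1S,2Z,3R,5R)-5-bromo-2-(2-bromoethylidene)-3-chloro-4,4-dimethylcyclohexan-1-ol
Conditions: HF·pyridine, THF (polyethylene vessel), 0 °C to rt
Reagents that add atoms: none
Why: Fluoride-driven cleavage of the Si–O bond in an acidic, non-nucleophilic medium (all pyridine is protonated) removes the silyl group without substitution or elimination at the C8, C5 or C3 halides, and the C1–O bond is not broken.

Step 8
Reactants: 14 (1S,2Z,3R,5R)-5-bromo-2-(2-bromoethylidene)-3-chloro-4,4-dimethylcyclohexan-1-ol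
Product: 15 (1S,2Z,3R,5R)-5-bromo-2-(2-bromoethylidene)-3-chloro-4,4-dimethylcyclohexyl acetate (CNP0362553.1)
Conditions: Ac2O, Sc(OTf)3 (1 mol %), MeCN, −20 °C
Reagents that add atoms: acetic anhydride CC(=O)OC(C)=O
Why: Lewis-acid-catalysed acylation with acetic anhydride needs no nucleophilic amine that could quaternise on the allylic bromide, takes place at oxygen so that C1 stays S, and the allylic C1–O bond, flanked by CHCl and CH2Br, is too electron-poor to ionise at this temperature.

Compound list
1 | methyl (S)-glycidate | COC(=O)[C@@H]1CO1 | starting material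
2 | 2-methylprop-1-enylmagnesium bromide | CC(C)=C[Mg]Br | starting material
3 | methyl (S)-2-hydroxy-5-methylhex-4-enoate | COC(=O)[C@@H](O)CC=C(C)C | intermediate
4 | methyl (S)-5-methyl-2-(triethylsilyloxy)hex-4-enoate | COC(=O)[C@@H](O[Si](CC)(CC)CC)CC=C(C)C | intermediate
5 | dimethyl (1-diazo-2-oxopropyl)phosphonate | CC(=O)C(=[N+]=[N-])P(=O)(OC)OC | starting material
6 | (S)-5-methyl-2-(triethylsilyloxy)hex-4-enal | O=C[C@@H](O[Si](CC)(CC)CC)CC=C(C)C | intermediate
7 | (S)-triethyl[(6-methylhept-5-en-1-yn-3-yl)oxy]silane | C#C[C@@H](O[Si](CC)(CC)CC)CC=C(C)C | intermediate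
8 | (S)-6-methylhept-5-en-1-yn-3-ol | C#C[C@@H](O)CC=C(C)C | intermediate
9 | vinylmagnesium bromide | C=C[Mg]Br | starting material
10 | (S)-5-(3-methylbut-2-enyl)-4-vinyl-2,5-dihydro-1,2-oxamagnesole | C=CC1=C[Mg]O[C@H]1CC=C(C)C | intermediate
11 | (S,Z)-3-(chloromethylidene)-7-methylocta-1,6-dien-4-ol | O[C@H](/C(C=C)=C\Cl)CC=C(C)C | intermediate
12 | (S,Z)-3-(chloromethylidene)-7-methylocta-1,6-dien-4-yl tert-butyldimethylsilyl ether | CC(C)(C)[Si](C)(C)O[C@H](/C(C=C)=C\Cl)CC=C(C)C | intermediate
13 | tert-butyl{[(1S,2Z,3R,5R)-5-bromo-2-(2-bromoethylidene)-3-chloro-4,4-dimethylcyclohexyl]oxy}dimethylsilane | CC(C)(C)[Si](C)(C)O[C@H]1C[C@@H](Br)C(C)(C)[C@H](Cl)/C1=C\CBr | intermediate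
14 | (1S,2Z,3R,5R)-5-bromo-2-(2-bromoethylidene)-3-chloro-4,4-dimethylcyclohexan-1-ol | O[C@H]1C[C@@H](Br)C(C)(C)[C@H](Cl)/C1=C\CBr | intermediate
15 | (1S,2Z,3R,5R)-5-bromo-2-(2-bromoethylidene)-3-chloro-4,4-dimethylcyclohexyl acetate | CC(=O)O[C@H]1C[C@@H](Br)C(C)(C)[C@H](Cl)/C1=C\CBr | target

Total step count: 8. Longest linear sequence: 8 steps (1 to 15).

Steps most likely to fail

Step 6. The bromonium ion may be consumed by halide, by the silyl ether oxygen or by proton loss before the deactivated chlorodiene closes the ring. The reagent may also add to the diene, halide scrambling at C8 may go beyond what the exchange repairs, and the two faces of the prenyl alkene may be poorly told apart. The fallback sets out from 12 and returns at 13, and it separates the three bond formations with established organomercury chemistry. The ring closure itself still depends on the chlorodiene as terminator.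
- Hg(OCOCF3)2 in MeNO2 at −20 °C mercurates the prenyl alkene reversibly and without free halide, so a slow ring closure is not punished. It should give the cyclised mercurial bis(trifluoroacetate) F1, with trifluoroacetate held at C8.
- Aqueous KBr followed by NaHCO3 in aqueous methanol should give the bromomercurial allylic alcohol F2.
- Bromodemercuration (Br2, LiBr, pyridine, O2, 0 °C) favours the equatorial bromide and should give the bromo allylic alcohol F3. The C6=C7 alkene is shielded by its three electron-withdrawing allylic substituents.
- An Appel reaction (CBr4, PPh3, CH2Cl2, 0 °C) converts the primary allylic alcohol into 13.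

Step 4. Metalation of the terminal alkyne C–H may outrun carbometalation, vinyl transfer from copper may be sluggish, and the chlorinating agent may oxidise the magnesium alkoxide. The fallback sets out from 3 and returns at 12, and it makes the chloroalkene by olefination instead of carbometalation.
- t-BuMe2SiCl and imidazole should give the silyl ester F4.
- MeNH(OMe)·HCl with i-PrMgCl should give the Weinreb amide F5.
- Vinylmagnesium bromide 9 with an inverse acidic quench should give the vinyl ketone F6.
- A Wittig reaction follows with chloromethylenetriphenylphosphorane F7, made from (chloromethyl)triphenylphosphonium chloride and NaN(SiMe3)2 in THF at −78 °C. It should give 12 together with the E chlorodiene F8, which is removed by chromatography.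

Step 3. Over-reduction at the hydride stage, epimerisation of the α-silyloxy aldehyde in basic methanol, or evaporative loss of the small alcohol may erode the one-flask sequence. The fallback sets out from 4 and returns at 8, and it builds the alkyne without basic methanol.
- i-Bu2AlH reduction with a tartrate work-up allows isolation of aldehyde 6.
- Base-free dibromo-olefination (CBr4, PPh3, CH2Cl2, 0 °C) should give the dibromoalkene F9.
- n-BuLi (2 equiv, THF, −78 °C; Corey–Fuchs alkyne synthesis) leads through the lithium acetylide F10 to the silyl alkyne 7.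
- 1 M HCl in methanol releases 8.

Further compounds
F1 | step 6 | cyclised mercurial bis(trifluoroacetate) (C3–HgOCOCF3 and C8–OCOCF3, otherwise as 13) | CC(C)(C)[Si](C)(C)O[C@H]1C[C@@H]([Hg]OC(=O)C(F)(F)F)C(C)(C)[C@H](Cl)/C1=C\COC(=O)C(F)(F)F
F2 | step 6 | bromomercurial allylic alcohol (C3–HgBr and C8–OH, otherwise as 13) | CC(C)(C)[Si](C)(C)O[C@H]1C[C@@H]([Hg]Br)C(C)(C)[C@H](Cl)/C1=C\CO
F3 | step 6 | bromo allylic alcohol (C8–OH, otherwise as 13) | CC(C)(C)[Si](C)(C)O[C@H]1C[C@@H](Br)C(C)(C)[C@H](Cl)/C1=C\CO
F4 | step 4 | silyl ester, methyl (S)-2-(tert-butyldimethylsilyloxy)-5-methylhex-4-enoate | COC(=O)[C@@H](O[Si](C)(C)C(C)(C)C)CC=C(C)C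
F5 | step 4 | Weinreb amide, (S)-2-(tert-butyldimethylsilyloxy)-N-methoxy-N,5-dimethylhex-4-enamide | CON(C)C(=O)[C@@H](O[Si](C)(C)C(C)(C)C)CC=C(C)C
F6 | step 4 | vinyl ketone, (S)-4-(tert-butyldimethylsilyloxy)-7-methylocta-1,6-dien-3-one | C=CC(=O)[C@@H](O[Si](C)(C)C(C)(C)C)CC=C(C)C
F7 | step 4 | chloromethylenetriphenylphosphorane | ClC=P(c1ccccc1)(c1ccccc1)c1ccccc1
F8 | step 4 | E chlorodiene, (S,E)-3-(chloromethylidene)-7-methylocta-1,6-dien-4-yl tert-butyldimethylsilyl ether | CC(C)(C)[Si](C)(C)O[C@H](/C(C=C)=C/Cl)CC=C(C)C
F9 | step 3 | dibromoalkene, (S)-[(1,1-dibromo-6-methylhepta-1,5-dien-3-yl)oxy]triethylsilane | BrC(Br)=C[C@@H](O[Si](CC)(CC)CC)CC=C(C)C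
F10 | step 3 | lithium acetylide of 7 | [Li]C#C[C@@H](O[Si](CC)(CC)CC)CC=C(C)C
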